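Ring B (C1–C4) is cut away from ring A along C8a–C1 and C4a–C4. Because the fusion carbons C4a and C8a lie side by side next to the C5 oxygen, they can act as an aryne, while C1–C4 with the attached chain form a diene. One [4+2] addition of 3,4-dimethoxybenzyne to a (1E,3E)-1-acyloxy diene closes ring B, joins ring A to the whole C11–C17 chain and sets C1 and C4 as a cis pair; the C4 oxygen is later replaced by methyl with inversion. The diene, made from (S)-citronellal, carries C11, C15, a silylated C17 oxygen and an (R)-O-methylmandelate instead of acetate to screen one face.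

Key step: step 11

Numbering used below (also in the names of 21–31): ring B C1 (bears the side chain), C2, C3, C4 (bears methyl); fusion carbons C4a and C8a; ring A C5 and C6 (oxygens), C7 (carboxyl), C8 (H); side chain C11 (methyl-bearing, on C1), C12–C14, C15 (methyl-bearing), C17 (OCH2).

Assumption 1: the (R)-acid 8 is taken as the matched acyl group, on the model of an extended s-trans enol ester whose methoxy group eclipses the carbonyl, which places its phenyl ring over the diene face that must stay free; if the sense proves opposite, the (S)-acid is carried through the same steps.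

Assumption 2: in step 3 the (R)-BINAP complex is taken to add hydrogen to the same face of the HOCH2–C=C unit as in the hydrogenation of geraniol and nerol, which gives (R) at C15; otherwise the (S)-ligand is used.

Step 1
Reactants: 1 (S)-citronellal
Product: 2 (6S)-8,8-dimethoxy-2,6-dimethyloct-2-ene
Conditions: HC(OMe)3, MeOH, PPTS (cat.), rt
Reagents that add atoms: trimethyl orthoformate, COC(OC)OC; methanol, CO
Why: Acid-catalysed acetalisation with orthoformate as dehydrating agent should mask the aldehyde under conditions too mild for the carbonyl-ene cyclisation of citronellal, and C11 is untouched.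

Step 2
Reactants: 2 (6S)-8,8-dimethoxy-2,6-dimethyloct-2-ene
Product: 3 (2E,6S)-8,8-dimethoxy-2,6-dimethyloct-2-en-1-ol
Conditions: SeO2 (0.3 equiv), t-BuOOH (in decane), CH2Cl2, rt
Reagents that add atoms: tert-butyl hydroperoxide, CC(C)(C)OO
Why: Catalytic Riley allylic oxidation (ene reaction, then [2,3]-sigmatropic shift) should hydroxylate the (E)-methyl group of the trisubstituted alkene selectively, which installs the C17 oxygen without creating a stereocentre.

Step 3
Reactants: 3 (2E,6S)-8,8-dimethoxy-2,6-dimethyloct-2-en-1-ol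
Product: 4 (2R,6S)-8,8-dimethoxy-2,6-dimethyloctan-1-ol
Conditions: H2 (60 bar), Ru(OAc)2[(R)-BINAP] (1 mol%), MeOH, rt
Reagents that add atoms: none
Why: Noyori asymmetric hydrogenation of an allylic alcohol, in which the coordinated hydroxyl group and the chiral diphosphine select the alkene face, should set C15 as (R) under catalyst control, with the remote C11 centre and the acetal as bystanders.

Step 4
Reactants: 4 (2R,6S)-8,8-dimethoxy-2,6-dimethyloctan-1-ol
Product: 5 triisopropylsilyl ether of 4
Conditions: TIPSCl, imidazole, DMF, rt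
Reagents that add atoms: chlorotriisopropylsilane, CC(C)[Si](Cl)(C(C)C)C(C)C
Why: Standard silylation of a primary alcohol gives a triisopropylsilyl ether, chosen because it should outlast CsF in MeCN, K2CO3/MeOH, the Grignard step and the organolithium step.

Step 5
Reactants: 5 triisopropylsilyl ether of 4
Product: 6 (3S,7R)-3,7-dimethyl-8-(triisopropylsilyloxy)octanal
Conditions: TsOH·H2O (cat.), THF/H2O (4:1), rt
Reagents that add atoms: water, O
Why: Acid-catalysed acetal hydrolysis frees the aldehyde while a primary triisopropylsilyl ether should survive catalytic acid, and C11, being β to the carbonyl, cannot epimerise.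

Step 6
Reactants: 6 (3S,7R)-3,7-dimethyl-8-(triisopropylsilyloxy)octanal
Product: 7 (2E,5S,9R)-5,9-dimethyl-10-(triisopropylsilyloxy)dec-2-enal
Conditions: Ph3P=CHCHO (1.1 equiv), PhMe, 80 °C
Reagents that add atoms: (triphenylphosphoranylidene)acetaldehyde, O=CC=P(c1ccccc1)(c1ccccc1)c1ccccc1
Why: Wittig olefination with the stabilised formyl ylide should give the (E)-enal and adds the two carbons that become C3 and C4, the saturated aldehyde reacting faster than the enal formed.

Step 7
Reactants: 7 (2E,5S,9R)-5,9-dimethyl-10-(triisopropylsilyloxy)dec-2-enal; 8 (R)-2-methoxy-2-phenylacetic acid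
Product: 11 (1E,3E,5S,9R)-5,9-dimethyl-10-(triisopropylsilyloxy)deca-1,3-dien-1-yl (2R)-2-methoxy-2-phenylacetate, via acid chloride 9 (not isolated), via potassium dienolate 10 (not isolated)
Conditions: 8, (COCl)2, DMF (cat.), CH2Cl2, 0 °C → rt, evaporate; 7, KN(SiMe3)2, THF, −78 °C; then add 9, −78 → 0 °C
Reagents that add atoms: none
Why: γ-Deprotonation of the s-trans enal should give the extended (1E,3E)-dienolate (the branched C11 end avoids the cis position), and its O-acylation by the acid chloride at −78 °C, the standard route to 1-acyloxy-1,3-dienes, should leave the mandelate centre intact; any (Z)-isomer is a poor diene and is expected to remain unchanged in step 11.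

Step 8
Reactants: 12 3,4-dimethoxyphenol
Product: 13 3,4-dimethoxyphenyl N-isopropylcarbamate
Conditions: i-PrNCO, Et3N (cat.), CH2Cl2, rt
Reagents that add atoms: isopropyl isocyanate, CC(C)N=C=O
Why: Base-catalysed addition of the phenol to the isocyanate gives a secondary carbamate, a strong directing group for ortho-lithiation that can be removed later under mild conditions.

Step 9
Reactants: 13 3,4-dimethoxyphenyl N-isopropylcarbamate
Product: 17 3,4-dimethoxy-2-(trimethylsilyl)phenyl N-isopropylcarbamate, via N-silyl carbamate 14 (not isolated), via aryllithium 15 (not isolated), via N-silyl arylsilane 16 (not isolated)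
Conditions: TBSOTf, TMEDA, Et2O, 0 °C → rt; n-BuLi, TMEDA, −78 °C; TMSCl, −78 °C → rt; aq. NaHSO4
Reagents that add atoms: chlorotrimethylsilane, C[Si](C)(C)Cl
Why: Directed ortho-metalation of the N-silylated carbamate should occur at C2, the position flanked by the carbamate and the 3-methoxy group, and silylation of the aryllithium followed by N–Si hydrolysis on work-up gives the arylsilane.

Step 10
Reactants: 17 3,4-dimethoxy-2-(trimethylsilyl)phenyl N-isopropylcarbamate
Product: 19 3,4-dimethoxy-2-(trimethylsilyl)phenyl trifluoromethanesulfonate, via silylphenol 18 (not isolated)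
Conditions: Et2NH, DBU, MeCN, 40 °C; then PhNTf2, rt
Reagents that add atoms: N-phenylbis(trifluoromethanesulfonimide), O=S(=O)(N(c1ccccc1)S(=O)(=O)C(F)(F)F)C(F)(F)F
Why: Base-induced cleavage of the secondary carbamate (elimination to isopropyl isocyanate, which Et2NH traps) frees the phenoxide, and this is triflated in the same flask.

Step 11
Reactants: 11 (1E,3E)-dienyl (R)-O-methylmandelate; 19 3,4-dimethoxy-2-(trimethylsilyl)phenyl trifluoromethanesulfonate
Product: 21 cis-(1R,4S)-4-acyloxy-1-alkyl-5,6-dimethoxy-1,4-dihydronaphthalene (acyl = (R)-O-methylmandeloyl; alkyl = C11–C17 chain with C17 OTIPS), via aryne 20 (not isolated)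
Conditions: 19 (1.5 equiv, slow addition), CsF (3 equiv), MeCN/PhMe (1:1), rt
Reagents that add atoms: none
Why: Fluoride removes the trimethylsilyl group of 19 and triflate leaves, giving aryne 20, which adds to the s-cis conformer of diene 11 in a concerted suprafacial [4+2] cycloaddition; the closest known reaction type is the Diels–Alder addition of arynes from silyl triflates to acyclic (E,E)-1-oxygenated dienes. Ring B is closed by an intermolecular [4+2] annulation that forms C8a–C1 and C4a–C4 together. Because both diene termini carry their substituents on the outside (E,E), the C1 chain and the C4 acyloxy group must emerge cis. The diene face used (Re at C1 and at C4) fixes C1 relative to C11: the C11 centre favours it weakly (with C11–H eclipsing C1=C2, the methyl group and not the long chain lies on that face) and the phenyl ring of the (R)-mandelate is meant to cover the other face. Regiochemistry rests on the C5 methoxy group, which makes C8a the electrophilic aryne carbon, so that the more nucleophilic alkyl-bearing diene terminus (remote from the acyloxy donor) bonds there and the oxygenated terminus bonds to C4a. The step also needs cycloaddition to outrun the ene reaction at C11–H, for which the s-cis-accessible (E,E)-diene and an excess of 19 are relied on.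

Step 12
Reactants: 21 cis-4-acyloxy-1-alkyl-5,6-dimethoxy-1,4-dihydronaphthalene
Product: 22 cis-(1S,4S)-4-acyloxy-1-alkyl-5,6-dimethoxytetralin (acyl = (R)-O-methylmandeloyl)
Conditions: 2-O2NC6H4SO2NHNH2, Et3N, CH2Cl2, rt (crude 21 used at once)
Reagents that add atoms: none
Why: Concerted syn transfer of two hydrogens from diimide should saturate C2=C3 without hydrogenolysis of the allylic benzylic ester, which removes the path to a naphthalene by loss of the acid and changes no stereocentre.

Step 13
Reactants: 22 cis-4-acyloxy-1-alkyl-5,6-dimethoxytetralin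
Product: 23 cis-(1S,4S)-1-alkyl-5,6-dimethoxytetralin-4-ol
Conditions: K2CO3, MeOH/THF, rt
Reagents that add atoms: none
Why: Base-catalysed methanolysis of the activated α-alkoxy ester breaks only the acyl C–O bond, so the cis C4 alcohol should be released with retention and the auxiliary leaves as its methyl ester.

Step 14
Reactants: 23 cis-1-alkyl-5,6-dimethoxytetralin-4-ol
Product: 24 cis-(1S,4S)-1-alkyl-4,5,6-trimethoxytetralin
Conditions: NaH, MeI, THF, 0 °C → rt
Reagents that add atoms: iodomethane, CI
Why: Williamson etherification of the alkoxide gives the benzylic methyl ether required as leaving group for the nickel-catalysed coupling, with the C4 configuration retained.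

Step 15
Reactants: 24 cis-1-alkyl-4,5,6-trimethoxytetralin
Product: 25 trans-(1S,4R)-1-alkyl-5,6-dimethoxy-4-methyltetralin
Conditions: Ni(cod)2 (10 mol%), rac-BINAP (20 mol%), MeMgI (3 equiv), PhMe, rt
Reagents that add atoms: methylmagnesium iodide, C[Mg]I
Why: Proposed new method: a zerovalent nickel–diphosphine complex should attack the benzylic C4–O bond from the face opposite the leaving methoxy group, which is activated by magnesium chelated between the C4 and C5 oxygens (SN2-like oxidative addition with inversion), and transmetalation with MeMgI followed by reductive elimination with retention then places the methyl group trans to the C1 chain; the closest known reaction type is the stereospecific, invertive nickel-catalysed Kumada coupling of secondary benzylic methyl ethers with MeMgI, so far shown for naphthyl- and diaryl-substituted ethers but not for an ether on a single benzene ring.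

Step 16
Reactants: 25 trans-1-alkyl-5,6-dimethoxy-4-methyltetralin
Product: 27 tert-butyl trans-1-alkyl-5,6-dimethoxy-4-methyltetralin-7-carboxylate, via aryllithium 26 (not isolated)
Conditions: n-BuLi, TMEDA, Et2O, 0 °C → rt; then Boc2O, −78 °C → rt
Reagents that add atoms: di-tert-butyl dicarbonate, CC(C)(C)OC(=O)OC(=O)OC(C)(C)C
Why: Directed ortho-metalation beside the C6 methoxy group can only occur at C7 (C8 has no neighbouring oxygen), and acylation of the aryllithium by Boc2O should give the tert-butyl ester, so that the carboxyl group enters already protected.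

Step 17
Reactants: 27 tert-butyl trans-1-alkyl-5,6-dimethoxy-4-methyltetralin-7-carboxylate
Product: 28 C17 alcohol of 27
Conditions: Bu4NF, THF, rt
Reagents that add atoms: none
Why: Fluoride-induced desilylation frees the primary C17 alcohol, while the tert-butyl ester and the aryl methyl ethers are inert.

Step 18
Reactants: 28 C17 alcohol; 29 (E)-3,4-dimethoxycinnamic acid
Product: 30 C17 (E)-3,4-dimethoxycinnamate of 28
Conditions: EDC·HCl, DMAP, CH2Cl2, rt
Reagents that add atoms: none
Why: Steglich esterification of the unhindered primary alcohol should be clean because every phenol is still a methyl ether and the ring carboxyl is a tert-butyl ester, so only one hydroxyl group can be acylated.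

Step 19
Reactants: 30 C17 (E)-3,4-dimethoxycinnamate
Product: 31 CNP0492979.1
Conditions: BBr3 (10 equiv), CH2Cl2, −78 → 0 °C; then H2O
Reagents that add atoms: none
Why: Lewis acid-mediated dealkylation by BBr3 (bromide attack on the four O-methyl groups, loss of the tert-butyl cation from the ester) should unveil both catechols and the acid at low temperature, where a primary alkyl cinnamate is expected to survive and no stereocentre is touched.

Compound list ("alkyl" in the step lines = (2S,6R)-6-methyl-7-(triisopropylsilyloxy)heptan-2-yl)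

1 | (S)-citronellal, (3S)-3,7-dimethyloct-6-enal | CC(C)=CCC[C@H](C)CC=O | starting material
2 | (6S)-8,8-dimethoxy-2,6-dimethyloct-2-ene | CC(C)=CCC[C@H](C)CC(OC)OC | intermediate
3 | (2E,6S)-8,8-dimethoxy-2,6-dimethyloct-2-en-1-ol | OC/C(C)=C/CC[C@H](C)CC(OC)OC | intermediate
4 | (2R,6S)-8,8-dimethoxy-2,6-dimethyloctan-1-ol | C[C@H](CCC[C@H](C)CC(OC)OC)CO | intermediate
5 | [(2R,6S)-8,8-dimethoxy-2,6-dimethyloctyl]oxy-triisopropylsilane | C[C@H](CCC[C@H](C)CC(OC)OC)CO[Si](C(C)C)(C(C)C)C(C)C | intermediate
6 | (3S,7R)-3,7-dimethyl-8-(triisopropylsilyloxy)octanal | C[C@H](CCC[C@H](C)CC=O)CO[Si](C(C)C)(C(C)C)C(C)C | intermediate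
7 | (2E,5S,9R)-5,9-dimethyl-10-(triisopropylsilyloxy)dec-2-enal | C[C@H](CCC[C@H](C)C/C=C/C=O)CO[Si](C(C)C)(C(C)C)C(C)C | intermediate
8 | (R)-2-methoxy-2-phenylacetic acid ((R)-O-methylmandelic acid) | CO[C@@H](C(=O)O)c1ccccc1 | starting material
9 | (R)-2-methoxy-2-phenylacetyl chloride | CO[C@@H](C(=O)Cl)c1ccccc1 | intermediate (not isolated)
10 | potassium (1E,3E,5S,9R)-5,9-dimethyl-10-(triisopropylsilyloxy)deca-1,3-dien-1-olate | C[C@H](CCC[C@H](C)/C=C/C=C/[O-])CO[Si](C(C)C)(C(C)C)C(C)C.[K+] | intermediate (not isolated)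
11 | (1E,3E,5S,9R)-5,9-dimethyl-10-(triisopropylsilyloxy)deca-1,3-dien-1-yl (2R)-2-methoxy-2-phenylacetate | C[C@H](CCC[C@H](C)/C=C/C=C/OC(=O)[C@H](OC)c1ccccc1)CO[Si](C(C)C)(C(C)C)C(C)C | intermediate
12 | 3,4-dimethoxyphenol | COc1ccc(O)cc1OC | starting material
13 | 3,4-dimethoxyphenyl N-isopropylcarbamate | COc1ccc(OC(=O)NC(C)C)cc1OC | intermediate
14 | 3,4-dimethoxyphenyl N-(tert-butyldimethylsilyl)-N-isopropylcarbamate | COc1ccc(OC(=O)N(C(C)C)[Si](C)(C)C(C)(C)C)cc1OC | intermediate (not isolated)
15 | 2-lithio derivative of 14 | COc1ccc(OC(=O)N(C(C)C)[Si](C)(C)C(C)(C)C)c([Li])c1OC | intermediate (not isolated)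
16 | 3,4-dimethoxy-2-(trimethylsilyl)phenyl N-(tert-butyldimethylsilyl)-N-isopropylcarbamate | COc1ccc(OC(=O)N(C(C)C)[Si](C)(C)C(C)(C)C)c([Si](C)(C)C)c1OC | intermediate (not isolated)
17 | 3,4-dimethoxy-2-(trimethylsilyl)phenyl N-isopropylcarbamate | COc1ccc(OC(=O)NC(C)C)c([Si](C)(C)C)c1OC | intermediate
18 | 3,4-dimethoxy-2-(trimethylsilyl)phenol (as its amidinium salt) | COc1ccc(O)c([Si](C)(C)C)c1OC | intermediate (not isolated)
19 | 3,4-dimethoxy-2-(trimethylsilyl)phenyl trifluoromethanesulfonate | COc1ccc(OS(=O)(=O)C(F)(F)F)c([Si](C)(C)C)c1OC | intermediate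
20 | 3,4-dimethoxybenzyne (1,2-didehydro-3,4-dimethoxybenzene) | COC1=C(OC)C#CC=C1 | intermediate (not isolated)
21 | cis-(1R,4S)-5,6-dimethoxy-1-[(2S,6R)-6-methyl-7-(triisopropylsilyloxy)heptan-2-yl]-1,4-dihydronaphthalen-4-yl (2R)-2-methoxy-2-phenylacetate | C[C@H](CCC[C@H](C)[C@@H]1C=C[C@H](OC(=O)[C@H](OC)c3ccccc3)c2c1ccc(OC)c2OC)CO[Si](C(C)C)(C(C)C)C(C)C | intermediate
22 | cis-(1S,4S)-5,6-dimethoxy-1-[(2S,6R)-6-methyl-7-(triisopropylsilyloxy)heptan-2-yl]-1,2,3,4-tetrahydronaphthalen-4-yl (2R)-2-methoxy-2-phenylacetate | C[C@H](CCC[C@H](C)[C@@H]1CC[C@H](OC(=O)[C@H](OC)c3ccccc3)c2c1ccc(OC)c2OC)CO[Si](C(C)C)(C(C)C)C(C)C | intermediate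
23 | cis-(1S,4S)-5,6-dimethoxy-1-[(2S,6R)-6-methyl-7-(triisopropylsilyloxy)heptan-2-yl]-1,2,3,4-tetrahydronaphthalen-4-ol | C[C@H](CCC[C@H](C)[C@@H]1CC[C@H](O)c2c1ccc(OC)c2OC)CO[Si](C(C)C)(C(C)C)C(C)C | intermediate
24 | cis-(1S,4S)-4,5,6-trimethoxy-1-[(2S,6R)-6-methyl-7-(triisopropylsilyloxy)heptan-2-yl]-1,2,3,4-tetrahydronaphthalene | C[C@H](CCC[C@H](C)[C@@H]1CC[C@H](OC)c2c1ccc(OC)c2OC)CO[Si](C(C)C)(C(C)C)C(C)C | intermediate
25 | trans-(1S,4R)-5,6-dimethoxy-4-methyl-1-[(2S,6R)-6-methyl-7-(triisopropylsilyloxy)heptan-2-yl]-1,2,3,4-tetrahydronaphthalene | C[C@H](CCC[C@H](C)[C@@H]1CC[C@@H](C)c2c1ccc(OC)c2OC)CO[Si](C(C)C)(C(C)C)C(C)C | intermediate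
26 | 7-lithio derivative of 25 | C[C@H](CCC[C@H](C)[C@@H]1CC[C@@H](C)c2c1cc([Li])c(OC)c2OC)CO[Si](C(C)C)(C(C)C)C(C)C | intermediate (not isolated)
27 | tert-butyl trans-(1S,4R)-5,6-dimethoxy-4-methyl-1-[(2S,6R)-6-methyl-7-(triisopropylsilyloxy)heptan-2-yl]-1,2,3,4-tetrahydronaphthalene-7-carboxylate | C[C@H](CCC[C@H](C)[C@@H]1CC[C@@H](C)c2c1cc(C(=O)OC(C)(C)C)c(OC)c2OC)CO[Si](C(C)C)(C(C)C)C(C)C | intermediate
28 | tert-butyl trans-(1S,4R)-1-[(2S,6R)-7-hydroxy-6-methylheptan-2-yl]-5,6-dimethoxy-4-methyl-1,2,3,4-tetrahydronaphthalene-7-carboxylate | C[C@H](CCC[C@H](C)[C@@H]1CC[C@@H](C)c2c1cc(C(=O)OC(C)(C)C)c(OC)c2OC)CO | intermediate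
29 | (E)-3-(3,4-dimethoxyphenyl)prop-2-enoic acid (3,4-dimethoxycinnamic acid) | OC(=O)/C=C/c1ccc(OC)c(OC)c1 | starting material
30 | tert-butyl trans-(1S,4R)-1-[(2S,6R)-7-{[(E)-3-(3,4-dimethoxyphenyl)prop-2-enoyl]oxy}-6-methylheptan-2-yl]-5,6-dimethoxy-4-methyl-1,2,3,4-tetrahydronaphthalene-7-carboxylate | C[C@H](CCC[C@H](C)[C@@H]1CC[C@@H](C)c2c1cc(C(=O)OC(C)(C)C)c(OC)c2OC)COC(=O)/C=C/c1ccc(OC)c(OC)c1 | intermediate
31 | trans-(1S,4R)-1-[(2S,6R)-7-{[(E)-3-(3,4-dihydroxyphenyl)prop-2-enoyl]oxy}-6-methylheptan-2-yl]-5,6-dihydroxy-4-methyl-1,2,3,4-tetrahydronaphthalene-7-carboxylic acid (CNP0492979.1) | C[C@H](CCC[C@H](C)[C@@H]1CC[C@@H](C)c2c1cc(C(=O)O)c(O)c2O)COC(=O)/C=C/c1ccc(O)c(O)c1 | target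

Total step count: 19. Longest linear sequence: 16 steps (steps 1–7, 11, 12–19); the aryne precursor is a three-step side branch (steps 8–10).

Steps most likely to fail

1. Step 15 (bears the label). What may go wrong: oxidative addition at a benzylic carbon on a single, electron-rich benzene ring may be too slow; the ortho-methoxy group may let the ether ionise, eroding the inversion; β-hydride elimination may give a dihydronaphthalene. Fallback with known chemistry, setting out from 23 and returning at 25: Dess–Martin oxidation of 23 should give the C4 ketone F1. Addition of MeMgBr in the presence of CeCl3 gives the tertiary benzylic carbinol F2 (both C4 epimers). Acid-catalysed dehydration (TsOH, PhH, reflux) gives the 4-methyl-1,2-dihydronaphthalene F3. Asymmetric hydrogenation of this trisubstituted cyclic styrene, a well-established substrate class for cationic iridium N,P catalysts, is run with the enantiomer of [Ir(cod)(tBu-PHOX)]BArF that adds hydrogen to the face cis to the C1 chain, and gives 25. C4 is then set by the catalyst and no longer by substitution.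

2. Step 11. What may go wrong: poor facial selectivity, because neither the weakly biased C11 centre nor the distant mandelate holds the aryne to one diene face; beside this, ene reaction of the aryne at C11–H and loss of the acid from the adduct. Fallback, setting out from 7 and returning at 23: face control in the cycloaddition is given up and the two cis epimers are told apart later by an enzyme. Enal 7 is converted under equilibrating conditions (isopropenyl acetate, TsOH cat., 90 °C) into the dienyl acetate F4. Cycloaddition with 19 and CsF gives the cis acetoxy adduct F5 together with its C1,C4-epimer. Diimide reduction gives the tetralin acetate F6, and K2CO3/MeOH gives 23 mixed with the epimeric alcohol F7. Candida antarctica lipase B with vinyl acetate, which by the empirical rule for secondary benzylic carbinols acylates the (4R) centre, should convert F7 into its acetate F8 and leave 23, which is separated by chromatography.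

3. Step 19. What may go wrong: cleavage of the C17 ester C–O bond by BBr3, incomplete demethylation, or oxidation of the free catechols on work-up. Fallback, setting out from 28 and returning at 31: the caffeoyl unit is built last and without protecting groups. BBr3 (CH2Cl2, −78 → 0 °C) on 28, which has no C17 ester yet, gives the trihydroxy acid F9. Meldrum's acid (PhMe, 90 °C) acylates the primary aliphatic alcohol in preference to the phenols and gives the malonic half-ester F10. Knoevenagel–Doebner condensation with 3,4-dihydroxybenzaldehyde (pyridine, piperidine cat., 50 °C) with loss of CO2 gives the (E)-caffeate 31.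

Further compounds
F1 | step 15 | (1S)-5,6-dimethoxy-1-[(2S,6R)-6-methyl-7-(triisopropylsilyloxy)heptan-2-yl]-2,3-dihydro-1H-naphthalen-4-one (C4 ketone) | C[C@H](CCC[C@H](C)[C@@H]1CCC(=O)c2c1ccc(OC)c2OC)CO[Si](C(C)C)(C(C)C)C(C)C
F2 | step 15 | (1S)-5,6-dimethoxy-4-methyl-1-[(2S,6R)-6-methyl-7-(triisopropylsilyloxy)heptan-2-yl]-1,2,3,4-tetrahydronaphthalen-4-ol (C4 epimers) | C[C@H](CCC[C@H](C)[C@@H]1CCC(C)(O)c2c1ccc(OC)c2OC)CO[Si](C(C)C)(C(C)C)C(C)C
F3 | step 15 | (1S)-5,6-dimethoxy-4-methyl-1-[(2S,6R)-6-methyl-7-(triisopropylsilyloxy)heptan-2-yl]-1,2-dihydronaphthalene | C[C@H](CCC[C@H](C)[C@@H]1CC=C(C)c2c1ccc(OC)c2OC)CO[Si](C(C)C)(C(C)C)C(C)C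
F4 | step 11 | (1E,3E,5S,9R)-5,9-dimethyl-10-(triisopropylsilyloxy)deca-1,3-dien-1-yl acetate | C[C@H](CCC[C@H](C)/C=C/C=C/OC(C)=O)CO[Si](C(C)C)(C(C)C)C(C)C
F5 | step 11 | cis-(1R,4S)-5,6-dimethoxy-1-[(2S,6R)-6-methyl-7-(triisopropylsilyloxy)heptan-2-yl]-1,4-dihydronaphthalen-4-yl acetate (formed together with its C1,C4-epimer) | C[C@H](CCC[C@H](C)[C@@H]1C=C[C@H](OC(C)=O)c2c1ccc(OC)c2OC)CO[Si](C(C)C)(C(C)C)C(C)C
F6 | step 11 | cis-(1S,4S)-5,6-dimethoxy-1-[(2S,6R)-6-methyl-7-(triisopropylsilyloxy)heptan-2-yl]-1,2,3,4-tetrahydronaphthalen-4-yl acetate (formed together with its C1,C4-epimer) | C[C@H](CCC[C@H](C)[C@@H]1CC[C@H](OC(C)=O)c2c1ccc(OC)c2OC)CO[Si](C(C)C)(C(C)C)C(C)C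
F7 | step 11 | cis-(1R,4R)-5,6-dimethoxy-1-[(2S,6R)-6-methyl-7-(triisopropylsilyloxy)heptan-2-yl]-1,2,3,4-tetrahydronaphthalen-4-ol (unwanted epimer of 23) | C[C@H](CCC[C@H](C)[C@H]1CC[C@@H](O)c2c1ccc(OC)c2OC)CO[Si](C(C)C)(C(C)C)C(C)C
F8 | step 11 | cis-(1R,4R)-5,6-dimethoxy-1-[(2S,6R)-6-methyl-7-(triisopropylsilyloxy)heptan-2-yl]-1,2,3,4-tetrahydronaphthalen-4-yl acetate | C[C@H](CCC[C@H](C)[C@H]1CC[C@@H](OC(C)=O)c2c1ccc(OC)c2OC)CO[Si](C(C)C)(C(C)C)C(C)C
F9 | step 19 | trans-(1S,4R)-5,6-dihydroxy-1-[(2S,6R)-7-hydroxy-6-methylheptan-2-yl]-4-methyl-1,2,3,4-tetrahydronaphthalene-7-carboxylic acid | C[C@H](CCC[C@H](C)[C@@H]1CC[C@@H](C)c2c1cc(C(=O)O)c(O)c2O)CO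
F10 | step 19 | trans-(1S,4R)-1-[(2S,6R)-7-(carboxyacetoxy)-6-methylheptan-2-yl]-5,6-dihydroxy-4-methyl-1,2,3,4-tetrahydronaphthalene-7-carboxylic acid | C[C@H](CCC[C@H](C)[C@@H]1CC[C@@H](C)c2c1cc(C(=O)O)c(O)c2O)COC(=O)CC(=O)O
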